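**Plan**

- Numbering: ring C1–C6 with C1 bearing the acetoxymethyl carbon C7; side chain numbered as a hept-4-en-2-yl group attached to ring C4.
- Retrosynthesis cuts, in order: the two acetates; the ring C1–C7 bond (back to an enol triflate of a 4-substituted cyclohexanone); the bond between ring C4 and side-chain carbinol C2; the side-chain C4=C5 alkene (cross-metathesis).
- Forward: the whole eight-carbon side chain is built by cross-metathesis and joined, as its α-lithiated carbinol benzoate, to a sec-alkyl boronic ester of the preformed six-membered ring (a cyclohexanone ketal). The ring alkene and C7 follow by enol triflate formation and hydroxymethylation, then desilylation and acetylation.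
- Enabling features: side-chain C2 carries oxygen, so it can serve as a lithiated carbinol ester that first attacks boron and then accepts the ring carbon from boron. Ring C4 lies on the mirror plane of a 4-substituted cyclohexanone, so it enters without configuration and becomes (R) only when one of the two α-CH2 groups is turned into the C1=C2 alkene.
- Stereochemistry: side-chain C2 from (R)-pent-4-en-2-ol (Mitsunobu inversion, then stereospecific 1,2-metalate rearrangement); C6 from (S)-2-methylglycidol; the E alkene from thermodynamic cross-metathesis; ring C4 from deprotonation by a chiral lithium amide.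

Key step: step 7

Remark: the sense of the chiral lithium amide in step 10 is assigned by analogy with 4-tert-butylcyclohexanone, whose C4 has the same priority pattern and for which the (R,R) amide favours the (S) enolate; the antipodal amide would be used if the analogy did not hold.

**Route**

Step 1
Reactants: 1 (2R)-pent-4-en-2-ol
Product: 2 (2S)-pent-4-en-2-yl 2,4,6-tri(propan-2-yl)benzoate
Conditions: 2,4,6-tri(propan-2-yl)benzoic acid, PPh3, DIAD, THF, 0 °C → rt
Reagents that add atoms: 2,4,6-tri(propan-2-yl)benzoic acid, CC(C)c1cc(C(C)C)c(C(=O)O)c(C(C)C)c1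
Why: Mitsunobu esterification displaces the oxyphosphonium of the secondary alcohol by the carboxylate in an SN2 step, so the (R) alcohol should give the (S) ester with inversion.

Step 2
Reactants: 3 [(2S)-2-methyloxiran-2-yl]methanol
Product: 4 tert-butyldimethyl{[(2R)-2-methyloxiran-2-yl]methoxy}silane
Conditions: TBSCl, imidazole, CH2Cl2, 0 °C → rt
Reagents that add atoms: tert-butyldimethylsilyl chloride, CC(C)(C)[Si](C)(C)Cl
Why: Silyl ether formation at the primary alcohol leaves the 2,2-disubstituted epoxide untouched; the stereocenter is not involved and its descriptor changes to (R) only through the priority change.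

Step 3
Reactants: 4 tert-butyldimethyl{[(2R)-2-methyloxiran-2-yl]methoxy}silane
Product: 5 (2R)-1-[(tert-butyldimethylsilyl)oxy]-2-methylbut-3-en-2-ol
Conditions: Me3SI (3 equiv), n-BuLi (2.9 equiv), THF, −10 °C → rt
Reagents that add atoms: trimethylsulfonium iodide, C[S+](C)C.[I-]
Why: Dimethylsulfonium methylide opens the epoxide at its CH2 terminus and the β-alkoxy sulfonium salt then loses dimethyl sulfide (one-carbon homologation of an epoxide to an allylic alcohol), so the C–O bond at the quaternary stereocenter is never broken.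

Step 4
Reactants: 2 (2S)-pent-4-en-2-yl 2,4,6-tri(propan-2-yl)benzoate (2 equiv); 5 (2R)-1-[(tert-butyldimethylsilyl)oxy]-2-methylbut-3-en-2-ol
Product: 6 (2S,4E,6R)-7-[(tert-butyldimethylsilyl)oxy]-6-hydroxy-6-methylhept-4-en-2-yl 2,4,6-tri(propan-2-yl)benzoate
Conditions: second-generation Grubbs catalyst RuCl2(=CHPh)(H2IMes)(PCy3) (5 mol %), CH2Cl2, 40 °C
Reagents that add atoms: none
Why: Olefin cross-metathesis between an unhindered homoallylic alkene (in excess, its homodimer re-enters the cycle) and a tertiary allylic alcohol that does not homodimerise should be selective and, under thermodynamic control, E-selective; no stereocenter is touched.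

Step 5
Reactants: 6 (2S,4E,6R)-7-[(tert-butyldimethylsilyl)oxy]-6-hydroxy-6-methylhept-4-en-2-yl 2,4,6-tri(propan-2-yl)benzoate
Product: 7 (2S,4E,6R)-7-[(tert-butyldimethylsilyl)oxy]-6-methyl-6-[(triethylsilyl)oxy]hept-4-en-2-yl 2,4,6-tri(propan-2-yl)benzoate
Conditions: TESOTf, 2,6-lutidine, CH2Cl2, −78 °C → 0 °C
Reagents that add atoms: triethylsilyl trifluoromethanesulfonate, CC[Si](CC)(CC)OS(=O)(=O)C(F)(F)F
Why: Silyl triflate silylation of the hindered tertiary alcohol removes the only acidic proton before the organolithium step, and the hindered aryl ester is inert.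

Step 6
Reactants: 8 8-bromo-1,4-dioxaspiro[4.5]decane
Product: 9 2-(1,4-dioxaspiro[4.5]decan-8-yl)-5,5-dimethyl-1,3,2-dioxaborinane
Conditions: B2neop2 (1.5 equiv), CuI (10 mol %), PPh3 (13 mol %), LiOMe (2 equiv), DMF, rt
Reagents that add atoms: bis(neopentyl glycolato)diboron, CC1(C)COB(OC1)B1OCC(C)(C)CO1
Why: Copper-catalysed borylation of an unactivated secondary alkyl bromide with a diboron reagent gives the sec-alkyl boronic ester; C8 of the spiro ketal lies on a mirror plane, so no stereochemistry arises.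

Step 7
Reactants: 7 (2S,4E,6R)-7-[(tert-butyldimethylsilyl)oxy]-6-methyl-6-[(triethylsilyl)oxy]hept-4-en-2-yl 2,4,6-tri(propan-2-yl)benzoate; 9 2-(1,4-dioxaspiro[4.5]decan-8-yl)-5,5-dimethyl-1,3,2-dioxaborinane
Product: 13 (2S,4E,6R)-7-[(tert-butyldimethylsilyl)oxy]-2-(1,4-dioxaspiro[4.5]decan-8-yl)-6-methyl-6-[(triethylsilyl)oxy]hept-4-en-2-ol, via lithiated benzoate 10 (not isolated), via lithium boronate complex 11 (not isolated), via tertiary boronic ester 12 (not isolated)
Conditions: s-BuLi (1.3 equiv), TMEDA (1.3 equiv), cyclopentyl methyl ether, −60 °C, 3 h; 9 (1.5 equiv), −60 °C → 40 °C; then 2 M NaOH, 30% H2O2, THF, 0 °C → rt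
Reagents that add atoms: hydrogen peroxide, OO
Why: The benzoate carbonyl of 7 binds s-BuLi/TMEDA and directs removal of the adjacent carbinol C–H with retention to give the configurationally stable α-oxy organolithium 10, which adds to boron of 9 with retention to give boronate complex 11; on warming, the ring carbon migrates from boron to carbon anti to the departing benzoate (1,2-metalate rearrangement, inversion at carbon) to give 12, and peroxide replaces boron by hydroxyl with retention. The closest known reaction type is the lithiation–borylation of secondary dialkyl 2,4,6-triisopropylbenzoates with neopentyl glycol boronic esters followed by oxidation to tertiary alcohols. No ring is closed. The new stereocenter, side-chain carbinol C2, is controlled by the (S) carbinol center of 7 through the stereospecific retention–inversion–retention sequence, which puts OH where H stood and the ring on the side opposite the departed benzoate oxygen, i.e. (2S); C8 of 9 lies on a mirror plane and carries no configuration at this stage. The step needs α-lithiation to outrun deprotonation of the allylic C3 methylene and needs the hindered tertiary carbanion to add to a secondary boronic ester; the first is secured by the complex-induced proximity effect of the benzoate and by the quaternary C6, which leaves C3 as the only allylic C–H site, the second by the small neopentyl glycol ester on boron and an excess of 9.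

Step 8
Reactants: 13 (2S,4E,6R)-7-[(tert-butyldimethylsilyl)oxy]-2-(1,4-dioxaspiro[4.5]decan-8-yl)-6-methyl-6-[(triethylsilyl)oxy]hept-4-en-2-ol
Product: 14 4-[(2S,4E,6R)-7-[(tert-butyldimethylsilyl)oxy]-2-hydroxy-6-methyl-6-[(triethylsilyl)oxy]hept-4-en-2-yl]cyclohexan-1-one
Conditions: PPTS (0.2 equiv), acetone/H2O (10:1), 50 °C
Reagents that add atoms: water, O
Why: Acid-catalysed ketal hydrolysis frees the ring ketone under conditions that a primary TBS ether and a hindered tertiary TES ether should survive, and any TES lost here is restored in step 9.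

Step 9
Reactants: 14 4-[(2S,4E,6R)-7-[(tert-butyldimethylsilyl)oxy]-2-hydroxy-6-methyl-6-[(triethylsilyl)oxy]hept-4-en-2-yl]cyclohexan-1-one
Product: 15 4-[(2S,4E,6R)-7-[(tert-butyldimethylsilyl)oxy]-6-methyl-2,6-bis[(triethylsilyl)oxy]hept-4-en-2-yl]cyclohexan-1-one
Conditions: TESOTf (2.5 equiv), 2,6-lutidine, CH2Cl2, −78 °C → −40 °C
Reagents that add atoms: triethylsilyl trifluoromethanesulfonate, CC[Si](CC)(CC)OS(=O)(=O)C(F)(F)F
Why: Silyl triflate silylation of the tertiary alcohol at low temperature with the weak base 2,6-lutidine is faster than enol silylation of the ketone and masks the last protic group before the amide base is used.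

Step 10
Reactants: 15 4-[(2S,4E,6R)-7-[(tert-butyldimethylsilyl)oxy]-6-methyl-2,6-bis[(triethylsilyl)oxy]hept-4-en-2-yl]cyclohexan-1-one
Product: 17 (4R)-4-[(2S,4E,6R)-7-[(tert-butyldimethylsilyl)oxy]-6-methyl-2,6-bis[(triethylsilyl)oxy]hept-4-en-2-yl]cyclohex-1-en-1-yl trifluoromethanesulfonate, via lithium enolate 16 (not isolated)
Conditions: (S,S)-bis(1-phenylethyl)amine (1.3 equiv), n-BuLi (1.25 equiv), LiCl (0.6 equiv), THF, −78 °C; then N-(5-chloropyridin-2-yl)triflimide (1.3 equiv), −78 °C → 0 °C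
Reagents that add atoms: N-(5-chloropyridin-2-yl)-1,1,1-trifluoro-N-(trifluoromethanesulfonyl)methanesulfonamide, FC(F)(F)S(=O)(=O)N(c1ccc(Cl)cn1)S(=O)(=O)C(F)(F)F
Why: Group-selective deprotonation of a conformationally locked 4-substituted cyclohexanone by a C2-symmetric chiral lithium amide with LiCl, followed by O-sulfonylation of the enolate with an N-aryl triflimide, fixes the ring alkene on one side and thereby makes C4 (R); the quaternary carbinol substituent should hold the chair with the side chain equatorial as tert-butyl does, and the (S,S) amide is expected to remove the axial α-hydrogen that leads to the (4R) enolate.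

Step 11
Reactants: 17 (4R)-4-[(2S,4E,6R)-7-[(tert-butyldimethylsilyl)oxy]-6-methyl-2,6-bis[(triethylsilyl)oxy]hept-4-en-2-yl]cyclohex-1-en-1-yl trifluoromethanesulfonate
Product: 18 {(4R)-4-[(2S,4E,6R)-7-[(tert-butyldimethylsilyl)oxy]-6-methyl-2,6-bis[(triethylsilyl)oxy]hept-4-en-2-yl]cyclohex-1-en-1-yl}methanol
Conditions: Bu3SnCH2OH (1.5 equiv), Pd(PPh3)4 (5 mol %), LiCl (3 equiv), 1,4-dioxane, 100 °C
Reagents that add atoms: (tributylstannyl)methanol, CCCC[Sn](CCCC)(CCCC)CO
Why: Stille cross-coupling of the alkenyl triflate (oxidative addition to zerovalent palladium, chloride-assisted transmetalation of the hydroxymethyl group, reductive elimination) installs C7 at the alcohol oxidation level with the alkene position fixed by the triflate.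

Step 12
Reactants: 18 {(4R)-4-[(2S,4E,6R)-7-[(tert-butyldimethylsilyl)oxy]-6-methyl-2,6-bis[(triethylsilyl)oxy]hept-4-en-2-yl]cyclohex-1-en-1-yl}methanol
Product: 19 (2R,3E,6S)-6-[(1R)-4-(hydroxymethyl)cyclohex-3-en-1-yl]-2-methylhept-3-ene-1,2,6-triol
Conditions: TBAF (4 equiv), THF, rt → 40 °C
Reagents that add atoms: none
Why: Fluoride-mediated cleavage of the three silyl ethers under basic, non-ionising conditions should spare the tertiary allylic alcohol and the trisubstituted alkene; no stereocenter is touched.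

Step 13
Reactants: 19 (2R,3E,6S)-6-[(1R)-4-(hydroxymethyl)cyclohex-3-en-1-yl]-2-methylhept-3-ene-1,2,6-triol
Product: 20 {(4R)-4-[(2S,4E,6R)-7-acetoxy-2,6-dihydroxy-6-methylhept-4-en-2-yl]cyclohex-1-en-1-yl}methyl acetate
Conditions: Ac2O (2.4 equiv), pyridine, CH2Cl2, 0 °C → rt
Reagents that add atoms: acetic anhydride, CC(=O)OC(C)=O
Why: Acylation with acetic anhydride/pyridine without a nucleophilic catalyst should be selective for the two primary hydroxyls because the two tertiary alcohols are too hindered to react, giving the target.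

**Compound list**

1 | (2R)-pent-4-en-2-ol | C[C@@H](O)CC=C | starting material
2 | (2S)-pent-4-en-2-yl 2,4,6-tri(propan-2-yl)benzoate | C[C@H](OC(=O)c1c(C(C)C)cc(C(C)C)cc1C(C)C)CC=C | intermediate
3 | [(2S)-2-methyloxiran-2-yl]methanol | C1[C@@](C)(O1)CO | starting material
4 | tert-butyldimethyl{[(2R)-2-methyloxiran-2-yl]methoxy}silane | C1[C@@](C)(O1)CO[Si](C)(C)C(C)(C)C | intermediate
5 | (2R)-1-[(tert-butyldimethylsilyl)oxy]-2-methylbut-3-en-2-ol | C=C[C@@](C)(O)CO[Si](C)(C)C(C)(C)C | intermediate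
6 | (2S,4E,6R)-7-[(tert-butyldimethylsilyl)oxy]-6-hydroxy-6-methylhept-4-en-2-yl 2,4,6-tri(propan-2-yl)benzoate | C[C@H](OC(=O)c1c(C(C)C)cc(C(C)C)cc1C(C)C)C/C=C/[C@@](C)(O)CO[Si](C)(C)C(C)(C)C | intermediate
7 | (2S,4E,6R)-7-[(tert-butyldimethylsilyl)oxy]-6-methyl-6-[(triethylsilyl)oxy]hept-4-en-2-yl 2,4,6-tri(propan-2-yl)benzoate | C[C@H](OC(=O)c1c(C(C)C)cc(C(C)C)cc1C(C)C)C/C=C/[C@@](C)(O[Si](CC)(CC)CC)CO[Si](C)(C)C(C)(C)C | intermediate
8 | 8-bromo-1,4-dioxaspiro[4.5]decane | BrC1CCC2(CC1)OCCO2 | starting material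
9 | 2-(1,4-dioxaspiro[4.5]decan-8-yl)-5,5-dimethyl-1,3,2-dioxaborinane | CC1(C)COB(OC1)C1CCC2(CC1)OCCO2 | intermediate
10 | (2S,4E,6R)-7-[(tert-butyldimethylsilyl)oxy]-2-lithio-6-methyl-6-[(triethylsilyl)oxy]hept-4-en-2-yl 2,4,6-tri(propan-2-yl)benzoate | C[C@]([Li])(OC(=O)c1c(C(C)C)cc(C(C)C)cc1C(C)C)C/C=C/[C@@](C)(O[Si](CC)(CC)CC)CO[Si](C)(C)C(C)(C)C | intermediate
11 | lithium boronate complex of 10 and 9 (boron bound to side-chain C2 and to C8 of the spiro ketal) | C[C@]([B-]1(OCC(C)(C)CO1)C1CCC2(CC1)OCCO2)(OC(=O)c1c(C(C)C)cc(C(C)C)cc1C(C)C)C/C=C/[C@@](C)(O[Si](CC)(CC)CC)CO[Si](C)(C)C(C)(C)C.[Li+] | intermediate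
12 | 2-[(2R,4E,6R)-7-[(tert-butyldimethylsilyl)oxy]-2-(1,4-dioxaspiro[4.5]decan-8-yl)-6-methyl-6-[(triethylsilyl)oxy]hept-4-en-2-yl]-5,5-dimethyl-1,3,2-dioxaborinane | C[C@@](B1OCC(C)(C)CO1)(C1CCC2(CC1)OCCO2)C/C=C/[C@@](C)(O[Si](CC)(CC)CC)CO[Si](C)(C)C(C)(C)C | intermediate
13 | (2S,4E,6R)-7-[(tert-butyldimethylsilyl)oxy]-2-(1,4-dioxaspiro[4.5]decan-8-yl)-6-methyl-6-[(triethylsilyl)oxy]hept-4-en-2-ol | C[C@@](O)(C1CCC2(CC1)OCCO2)C/C=C/[C@@](C)(O[Si](CC)(CC)CC)CO[Si](C)(C)C(C)(C)C | intermediate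
14 | 4-[(2S,4E,6R)-7-[(tert-butyldimethylsilyl)oxy]-2-hydroxy-6-methyl-6-[(triethylsilyl)oxy]hept-4-en-2-yl]cyclohexan-1-one | C[C@@](O)(C1CCC(=O)CC1)C/C=C/[C@@](C)(O[Si](CC)(CC)CC)CO[Si](C)(C)C(C)(C)C | intermediate
15 | 4-[(2S,4E,6R)-7-[(tert-butyldimethylsilyl)oxy]-6-methyl-2,6-bis[(triethylsilyl)oxy]hept-4-en-2-yl]cyclohexan-1-one | C[C@@](O[Si](CC)(CC)CC)(C1CCC(=O)CC1)C/C=C/[C@@](C)(O[Si](CC)(CC)CC)CO[Si](C)(C)C(C)(C)C | intermediate
16 | lithium (4R)-4-[(2S,4E,6R)-7-[(tert-butyldimethylsilyl)oxy]-6-methyl-2,6-bis[(triethylsilyl)oxy]hept-4-en-2-yl]cyclohex-1-en-1-olate | [Li]OC1=CC[C@H]([C@@](C)(O[Si](CC)(CC)CC)C/C=C/[C@@](C)(O[Si](CC)(CC)CC)CO[Si](C)(C)C(C)(C)C)CC1 | intermediate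
17 | (4R)-4-[(2S,4E,6R)-7-[(tert-butyldimethylsilyl)oxy]-6-methyl-2,6-bis[(triethylsilyl)oxy]hept-4-en-2-yl]cyclohex-1-en-1-yl trifluoromethanesulfonate | FC(F)(F)S(=O)(=O)OC1=CC[C@H]([C@@](C)(O[Si](CC)(CC)CC)C/C=C/[C@@](C)(O[Si](CC)(CC)CC)CO[Si](C)(C)C(C)(C)C)CC1 | intermediate
18 | {(4R)-4-[(2S,4E,6R)-7-[(tert-butyldimethylsilyl)oxy]-6-methyl-2,6-bis[(triethylsilyl)oxy]hept-4-en-2-yl]cyclohex-1-en-1-yl}methanol | OCC1=CC[C@H]([C@@](C)(O[Si](CC)(CC)CC)C/C=C/[C@@](C)(O[Si](CC)(CC)CC)CO[Si](C)(C)C(C)(C)C)CC1 | intermediate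
19 | (2R,3E,6S)-6-[(1R)-4-(hydroxymethyl)cyclohex-3-en-1-yl]-2-methylhept-3-ene-1,2,6-triol | OCC1=CC[C@H]([C@@](C)(O)C/C=C/[C@@](C)(O)CO)CC1 | intermediate
20 | {(4R)-4-[(2S,4E,6R)-7-acetoxy-2,6-dihydroxy-6-methylhept-4-en-2-yl]cyclohex-1-en-1-yl}methyl acetate | CC(=O)OCC1=CC[C@H]([C@@](C)(O)C/C=C/[C@@](C)(O)COC(C)=O)CC1 | target

**Step count**

Total: 13 steps. Longest linear sequence: 11 steps (steps 2, 3, 4, 5, 7, 8, 9, 10, 11, 12, 13, from compound 3).

**Steps most likely to fail, with fallbacks**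

1. Step 7. The base may deprotonate the allylic C3 methylene, with loss of the benzoate by elimination, or the hindered tertiary carbanion may be captured too slowly by the secondary boronic ester and decompose before the boronate complex forms. The fallback sets out from 5 and comes back at 15; it no longer makes the ring C4–carbinol bond but starts with it in place. Commercially available 1-(1,4-dioxaspiro[4.5]decan-8-yl)ethan-1-one F1 is allylated by reagent-controlled asymmetric allylboration (B-allyl-10-phenyl-9-borabicyclo[3.3.2]decane of the configuration that gives the (S) carbinol) to (2S)-2-(1,4-dioxaspiro[4.5]decan-8-yl)pent-4-en-2-ol F2. Cross-metathesis of F2 with 5 under the conditions of step 4 should give (2S,4E,6R)-7-[(tert-butyldimethylsilyl)oxy]-2-(1,4-dioxaspiro[4.5]decan-8-yl)-6-methylhept-4-ene-2,6-diol F3. PPTS in aqueous acetone then frees 4-[(2S,4E,6R)-7-[(tert-butyldimethylsilyl)oxy]-2,6-dihydroxy-6-methylhept-4-en-2-yl]cyclohexan-1-one F4, and excess TESOTf/2,6-lutidine silylates both tertiary hydroxyls to give 15.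

2. Step 10. The chiral amide may discriminate poorly between the two diastereotopic α-methylene groups, or the enolate may equilibrate before triflation; either would give both C4 epimers of 17, which are unlikely to be separable. The fallback sets out from 15 and comes back at 18, and places the oxygen by catalysis instead of by a stoichiometric base. D-Proline-catalysed α-aminoxylation with nitrosobenzene in DMSO (axial attack on the enamine of the chair with the side chain equatorial puts oxygen on the required α-carbon; the isomer from the other α-carbon is a diastereomer that should be separable) gives (2S,4R)-2-(anilinooxy)-4-[(2S,4E,6R)-7-[(tert-butyldimethylsilyl)oxy]-6-methyl-2,6-bis[(triethylsilyl)oxy]hept-4-en-2-yl]cyclohexan-1-one F5. Zn/AcOH in THF cleaves the N–O bond to (2S,4R)-2-hydroxy-4-[(2S,4E,6R)-7-[(tert-butyldimethylsilyl)oxy]-6-methyl-2,6-bis[(triethylsilyl)oxy]hept-4-en-2-yl]cyclohexan-1-one F6, which is acetylated at once (Ac2O, pyridine, DMAP), to prevent migration of the carbonyl through the enediol, giving (1S,5R)-2-oxo-5-[(2S,4E,6R)-7-[(tert-butyldimethylsilyl)oxy]-6-methyl-2,6-bis[(triethylsilyl)oxy]hept-4-en-2-yl]cyclohexyl acetate F7. Non-basic methylenation of the ketone with Cp2TiMe2 in toluene at 65 °C gives (1S,5R)-2-methylidene-5-[(2S,4E,6R)-7-[(tert-butyldimethylsilyl)oxy]-6-methyl-2,6-bis[(triethylsilyl)oxy]hept-4-en-2-yl]cyclohexyl acetate F8. A 1,3-acetate shift catalysed by PdCl2(MeCN)2 (divalent palladium, THF, rt) moves the alkene into the ring and gives {(4R)-4-[(2S,4E,6R)-7-[(tert-butyldimethylsilyl)oxy]-6-methyl-2,6-bis[(triethylsilyl)oxy]hept-4-en-2-yl]cyclohex-1-en-1-yl}methyl acetate F9. K2CO3 in MeOH then gives 18.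

3. Step 11. Transmetalation of the hydroxymethyl group may be slow, so that protodestannylation of the reagent and reduction of the triflate compete. The fallback sets out from 17 and comes back at 18, and brings C7 in at the ester oxidation level. Carbonylation (Pd(OAc)2, PPh3, CO at 1 atm, MeOH, Et3N, DMF) gives methyl (4R)-4-[(2S,4E,6R)-7-[(tert-butyldimethylsilyl)oxy]-6-methyl-2,6-bis[(triethylsilyl)oxy]hept-4-en-2-yl]cyclohex-1-ene-1-carboxylate F10. DIBAL-H in CH2Cl2 at −78 °C reduces F10 to 18.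

**Further compounds**

F1 | step 7 | 1-(1,4-dioxaspiro[4.5]decan-8-yl)ethan-1-one | CC(=O)C1CCC2(CC1)OCCO2
F2 | step 7 | (2S)-2-(1,4-dioxaspiro[4.5]decan-8-yl)pent-4-en-2-ol | C[C@@](O)(C1CCC2(CC1)OCCO2)CC=C
F3 | step 7 | (2S,4E,6R)-7-[(tert-butyldimethylsilyl)oxy]-2-(1,4-dioxaspiro[4.5]decan-8-yl)-6-methylhept-4-ene-2,6-diol | C[C@@](O)(C1CCC2(CC1)OCCO2)C/C=C/[C@@](C)(O)CO[Si](C)(C)C(C)(C)C
F4 | step 7 | 4-[(2S,4E,6R)-7-[(tert-butyldimethylsilyl)oxy]-2,6-dihydroxy-6-methylhept-4-en-2-yl]cyclohexan-1-one | C[C@@](O)(C1CCC(=O)CC1)C/C=C/[C@@](C)(O)CO[Si](C)(C)C(C)(C)C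
F5 | step 10 | (2S,4R)-2-(anilinooxy)-4-[(2S,4E,6R)-7-[(tert-butyldimethylsilyl)oxy]-6-methyl-2,6-bis[(triethylsilyl)oxy]hept-4-en-2-yl]cyclohexan-1-one | O=C1[C@@H](ONc2ccccc2)C[C@H]([C@@](C)(O[Si](CC)(CC)CC)C/C=C/[C@@](C)(O[Si](CC)(CC)CC)CO[Si](C)(C)C(C)(C)C)CC1
F6 | step 10 | (2S,4R)-2-hydroxy-4-[(2S,4E,6R)-7-[(tert-butyldimethylsilyl)oxy]-6-methyl-2,6-bis[(triethylsilyl)oxy]hept-4-en-2-yl]cyclohexan-1-one | O=C1[C@@H](O)C[C@H]([C@@](C)(O[Si](CC)(CC)CC)C/C=C/[C@@](C)(O[Si](CC)(CC)CC)CO[Si](C)(C)C(C)(C)C)CC1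
F7 | step 10 | (1S,5R)-2-oxo-5-[(2S,4E,6R)-7-[(tert-butyldimethylsilyl)oxy]-6-methyl-2,6-bis[(triethylsilyl)oxy]hept-4-en-2-yl]cyclohexyl acetate | O=C1[C@@H](OC(C)=O)C[C@H]([C@@](C)(O[Si](CC)(CC)CC)C/C=C/[C@@](C)(O[Si](CC)(CC)CC)CO[Si](C)(C)C(C)(C)C)CC1
F8 | step 10 | (1S,5R)-2-methylidene-5-[(2S,4E,6R)-7-[(tert-butyldimethylsilyl)oxy]-6-methyl-2,6-bis[(triethylsilyl)oxy]hept-4-en-2-yl]cyclohexyl acetate | C=C1[C@@H](OC(C)=O)C[C@H]([C@@](C)(O[Si](CC)(CC)CC)C/C=C/[C@@](C)(O[Si](CC)(CC)CC)CO[Si](C)(C)C(C)(C)C)CC1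
F9 | step 10 | {(4R)-4-[(2S,4E,6R)-7-[(tert-butyldimethylsilyl)oxy]-6-methyl-2,6-bis[(triethylsilyl)oxy]hept-4-en-2-yl]cyclohex-1-en-1-yl}methyl acetate | CC(=O)OCC1=CC[C@H]([C@@](C)(O[Si](CC)(CC)CC)C/C=C/[C@@](C)(O[Si](CC)(CC)CC)CO[Si](C)(C)C(C)(C)C)CC1
F10 | step 11 | methyl (4R)-4-[(2S,4E,6R)-7-[(tert-butyldimethylsilyl)oxy]-6-methyl-2,6-bis[(triethylsilyl)oxy]hept-4-en-2-yl]cyclohex-1-ene-1-carboxylate | COC(=O)C1=CC[C@H]([C@@](C)(O[Si](CC)(CC)CC)C/C=C/[C@@](C)(O[Si](CC)(CC)CC)CO[Si](C)(C)C(C)(C)C)CC1
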